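**Retrosynthetic overview**
1. Target 13 comes from 3,4'-dihydroxy-5,6,7,8-tetramethoxyflavone by chelation-directed cleavage of the peri 5-OMe; the 4'-OH is carried as a benzyl ether.
2. The 3-OH comes from epoxidation/isomerisation of the flavone C2=C3 bond (alkaline H2O2 on the chalcone is avoided, since 6'-alkoxychalcones give aurones).
3. Ring C is formed last, by oxidative cyclisation of a 2'-hydroxychalcone; rings A and B are bought as arenes.
4. The key C–C bond (Cα–Cβ) comes from a Claisen–Schmidt aldol condensation of 2'-hydroxy-3',4',5',6'-tetramethoxyacetophenone with 4-benzyloxybenzaldehyde.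
5. The acetophenone comes from 3,4,5-trimethoxyphenol by C-acetylation, ring bromination and Cu-mediated methoxylation.

**Assumptions**
- The target is achiral (no stereocentre), so no stereocontrol is needed; transient chiral intermediates are racemic and marked so.
- Acids and bases that only promote a step (BF3·OEt2, KOH, p-TsOH) are treated as promoters that the balanced equation does not consume.

**Route**

Step 1
Reactants: 1 3,4,5-trimethoxyphenol
Product: 2 2'-hydroxy-4',5',6'-trimethoxyacetophenone
Conditions: AcOH, BF3·OEt2, 90 °C, 2 h; then H2O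
Reagents that add atoms: acetic acid, CC(=O)O
Why: BF3-promoted Friedel–Crafts C-acylation (Fries-type) of the electron-rich phenol at one of its two equivalent ortho positions, with the boron-chelated product deactivated towards a second acylation.

Step 2
Reactants: 2 2'-hydroxy-4',5',6'-trimethoxyacetophenone
Product: 3 3'-bromo-2'-hydroxy-4',5',6'-trimethoxyacetophenone
Conditions: NBS (1.05 equiv), MeCN, 0 °C → rt
Reagents that add atoms: N-bromosuccinimide, O=C1CCC(=O)N1Br
Why: Electrophilic aromatic bromination at the only ring C–H, which is ortho to OH and para to OMe and therefore reacts faster than the ketone α-position.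

Step 3
Reactants: 3 3'-bromo-2'-hydroxy-4',5',6'-trimethoxyacetophenone
Product: 4 2'-hydroxy-3',4',5',6'-tetramethoxyacetophenone
Conditions: NaOMe (25% in MeOH, 6 equiv), CuBr (0.2 equiv), DMF, 110 °C, N2; then aq. HCl
Reagents that add atoms: sodium methoxide, [Na+].[O-]C
Why: Copper(I)-mediated Ullmann-type methoxylation of the aryl bromide (the bromovanillin-to-syringaldehyde type of exchange), which tolerates an ortho-phenoxide and a ring carbonyl.

Step 4
Reactants: 4 2'-hydroxy-3',4',5',6'-tetramethoxyacetophenone; 5 4-(benzyloxy)benzaldehyde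
Product: 7 (E)-4-benzyloxy-2'-hydroxy-3',4',5',6'-tetramethoxychalcone, via aldol adduct 6 (not isolated)
Conditions: KOH (50% aq., 10 equiv), EtOH, rt, 48 h; then 2 M HCl, 0 °C
Reagents that add atoms: none
Why: Claisen–Schmidt crossed aldol condensation in which the methyl-ketone enolate adds to the non-enolisable aldehyde and E1cB dehydration of racemic 6 gives the conjugated, thermodynamically favoured E-enone, so no stereocentre remains.

Step 5
Reactants: 7 (E)-4-benzyloxy-2'-hydroxy-3',4',5',6'-tetramethoxychalcone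
Product: 9 4'-benzyloxy-5,6,7,8-tetramethoxyflavone, via flavanone 8 (not isolated)
Conditions: I2 (0.1 equiv), DMSO, 130 °C, 3 h; then aq. Na2S2O3
Reagents that add atoms: none
Why: Iodine-catalysed oxidative cyclisation, in which intramolecular oxa-Michael addition gives racemic flavanone 8 and α-iodination/HI elimination gives the flavone, with DMSO reoxidising HI to I2.

Step 6
Reactants: 9 4'-benzyloxy-5,6,7,8-tetramethoxyflavone
Product: 11 4'-benzyloxy-3-hydroxy-5,6,7,8-tetramethoxyflavone, via flavone epoxide 10 (not isolated)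
Conditions: DMDO (0.07 M in acetone, 3 equiv), CH2Cl2, 0 °C → rt, 24 h, dark; evaporate; then p-TsOH·H2O (0.1 equiv), CH2Cl2, rt
Reagents that add atoms: dimethyldioxirane, CC1(C)OO1
Why: Dioxirane epoxidation of the C2=C3 bond gives the racemic cis-fused epoxide 10, and acid-catalysed opening to the O1-stabilised C2 cation with loss of H-3 gives the 3-hydroxyflavone, removing both stereocentres.

Step 7
Reactants: 11 4'-benzyloxy-3-hydroxy-5,6,7,8-tetramethoxyflavone
Product: 12 3,4'-dihydroxy-5,6,7,8-tetramethoxyflavone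
Conditions: H2 (1 atm), 10% Pd/C, EtOAc–MeOH (1:1), rt
Reagents that add atoms: none
Why: Catalytic hydrogenolysis of the benzyl aryl ether, under which the chromone C2=C3 bond and the aryl methyl ethers are inert.

Step 8
Reactants: 12 3,4'-dihydroxy-5,6,7,8-tetramethoxyflavone
Product: 13 3,5,4'-trihydroxy-6,7,8-trimethoxyflavone
Conditions: BCl3 (1 M in CH2Cl2, 5 equiv), CH2Cl2, −78 → 0 °C; then MeOH, 1 M HCl
Reagents that add atoms: none
Why: Chelation-controlled Lewis-acid ether cleavage, in which boron bound to the C4 carbonyl activates only the peri 5-OMe for chloride attack on its methyl group while the 6-, 7- and 8-OMe groups lack this assistance at or below 0 °C.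

**Compound list**
1 | 3,4,5-trimethoxyphenol | COc1cc(O)cc(OC)c1OC | starting material
2 | 2'-hydroxy-4',5',6'-trimethoxyacetophenone | CC(=O)c1c(O)cc(OC)c(OC)c1OC | intermediate
3 | 3'-bromo-2'-hydroxy-4',5',6'-trimethoxyacetophenone | CC(=O)c1c(O)c(Br)c(OC)c(OC)c1OC | intermediate
4 | 2'-hydroxy-3',4',5',6'-tetramethoxyacetophenone | CC(=O)c1c(O)c(OC)c(OC)c(OC)c1OC | intermediate
5 | 4-(benzyloxy)benzaldehyde | O=Cc1ccc(OCc2ccccc2)cc1 | starting material
6 | aldol adduct: 3-[4-(benzyloxy)phenyl]-3-hydroxy-1-(2-hydroxy-3,4,5,6-tetramethoxyphenyl)propan-1-one (racemic, not isolated) | O=C(CC(O)c1ccc(OCc2ccccc2)cc1)c1c(O)c(OC)c(OC)c(OC)c1OC | intermediate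
7 | (E)-4-benzyloxy-2'-hydroxy-3',4',5',6'-tetramethoxychalcone | O=C(/C=C/c1ccc(OCc2ccccc2)cc1)c1c(O)c(OC)c(OC)c(OC)c1OC | intermediate
8 | flavanone: 2-[4-(benzyloxy)phenyl]-5,6,7,8-tetramethoxychroman-4-one (racemic, not isolated) | O=C1CC(c2ccc(OCc3ccccc3)cc2)Oc2c(OC)c(OC)c(OC)c(OC)c12 | intermediate
9 | 4'-benzyloxy-5,6,7,8-tetramethoxyflavone | O=c1cc(-c2ccc(OCc3ccccc3)cc2)oc2c(OC)c(OC)c(OC)c(OC)c12 | intermediate
10 | flavone epoxide: 2,3-epoxide of 9 (racemic, cis-fused, one enantiomer written, not isolated) | O=C1c2c(OC)c(OC)c(OC)c(OC)c2O[C@@]2(c3ccc(OCc4ccccc4)cc3)O[C@@H]12 | intermediate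
11 | 4'-benzyloxy-3-hydroxy-5,6,7,8-tetramethoxyflavone | O=c1c(O)c(-c2ccc(OCc3ccccc3)cc2)oc2c(OC)c(OC)c(OC)c(OC)c12 | intermediate
12 | 3,4'-dihydroxy-5,6,7,8-tetramethoxyflavone | O=c1c(O)c(-c2ccc(O)cc2)oc2c(OC)c(OC)c(OC)c(OC)c12 | intermediate
13 | 3,5,4'-trihydroxy-6,7,8-trimethoxyflavone | COc1c(OC)c(O)c2c(=O)c(O)c(-c3ccc(O)cc3)oc2c1OC | target

**Totals**
Total step count: 8. Longest linear sequence: 8 steps (1 → 13); aldehyde 5 enters at step 4.

**Steps most likely to fail, with fallbacks**

Step 3 (Cu-mediated methoxylation of a hindered bromide; hydrodebromination back to 2 is the likely side reaction). The fallback sets out from 1 and comes back at 4, putting the extra oxygen in before the acetyl group. Phenol 1 is ortho-formylated (MgCl2, Et3N, paraformaldehyde, MeCN, reflux) to 2-hydroxy-4,5,6-trimethoxybenzaldehyde F1. Dakin oxidation (H2O2, NaOH, N2, then acid) gives the air-sensitive 3,4,5-trimethoxybenzene-1,2-diol F2. This is methylated at once (Me2SO4, K2CO3, acetone, reflux) to pentamethoxybenzene F3. Friedel–Crafts acetylation at its single free position (AcCl, AlCl3, Et2O, 0 °C → rt) is accompanied by AlCl3 cleavage of one of the two equivalent flanking methyl ethers and gives 4 directly.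

Step 6 (slow epoxidation of an electron-poor alkene; possible oxidation of the benzylic CH2). The fallback sets out from 9 and comes back at 11 by C–H metalation instead of epoxidation. LDA in THF at −78 °C deprotonates C-3, and trapping with B(OMe)3 gives dimethyl [2-(4-benzyloxyphenyl)-5,6,7,8-tetramethoxy-4-oxo-4H-chromen-3-yl]boronate F4. Oxidation in the same flask with H2O2/AcOH gives 11.

Step 8 (two chelating sites, 3-OH and 5-OMe, may cause incomplete reaction or cleavage of 6-OMe as well). The fallback sets out from 9 and comes back at 13, moving the demethylation to the flavone stage, where only one chelating site exists. Excess BCl3 in CH2Cl2 (−78 → 0 °C) cleaves both the 5-OMe and the benzyl ether of 9 to give 5,4'-dihydroxy-6,7,8-trimethoxyflavone F5. Both phenols are benzylated (BnBr, K2CO3, DMF, 80 °C) to 4',5-bis(benzyloxy)-6,7,8-trimethoxyflavone F6. DMDO gives the racemic 2,3-epoxide of F6, flavone epoxide F7, which is not isolated, and p-TsOH converts it into 4',5-bis(benzyloxy)-3-hydroxy-6,7,8-trimethoxyflavone F8. Hydrogenolysis (H2, Pd/C) then removes both benzyl groups to give 13 with no selectivity demand in the last step.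

**Further compounds**
F1 | step 3 | 2-hydroxy-4,5,6-trimethoxybenzaldehyde | O=Cc1c(O)cc(OC)c(OC)c1OC
F2 | step 3 | 3,4,5-trimethoxybenzene-1,2-diol | Oc1c(O)cc(OC)c(OC)c1OC
F3 | step 3 | pentamethoxybenzene | COc1cc(OC)c(OC)c(OC)c1OC
F4 | step 6 | dimethyl [2-(4-benzyloxyphenyl)-5,6,7,8-tetramethoxy-4-oxo-4H-chromen-3-yl]boronate | COB(OC)c1c(-c2ccc(OCc3ccccc3)cc2)oc2c(OC)c(OC)c(OC)c(OC)c2c1=O
F5 | step 8 | 5,4'-dihydroxy-6,7,8-trimethoxyflavone | O=c1cc(-c2ccc(O)cc2)oc2c(OC)c(OC)c(OC)c(O)c12
F6 | step 8 | 4',5-bis(benzyloxy)-6,7,8-trimethoxyflavone | O=c1cc(-c2ccc(OCc3ccccc3)cc2)oc2c(OC)c(OC)c(OC)c(OCc3ccccc3)c12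
F7 | step 8 | 2,3-epoxide of F6 (racemic, cis-fused, one enantiomer written) | O=C1c2c(OCc3ccccc3)c(OC)c(OC)c(OC)c2O[C@@]2(c3ccc(OCc4ccccc4)cc3)O[C@@H]12
F8 | step 8 | 4',5-bis(benzyloxy)-3-hydroxy-6,7,8-trimethoxyflavone | O=c1c(O)c(-c2ccc(OCc3ccccc3)cc2)oc2c(OC)c(OC)c(OC)c(OCc3ccccc3)c12
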